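The synthesis rests on disconnecting the bond between the quaternary, methyl-bearing carbon C8 and the methine C9, the ring-fusion bond shared by cyclohexane ring B and cyclohexene ring C. A base-mediated intramolecular Michael addition/aldol condensation (Robinson-type annulation) forms this hindered bond, then C12–C13, in one operation: it closes rings B and C, sets C8 and C9 and delivers the ring-C enone. It exploits the 1,5-relationship between C14 (an ethyl ketone) and C12 (an enal carbonyl) across C8–C9. The precursor is a ring-A cyclohexenol whose adjacent carbons C5 and C10 carry a 3-methyl-4-oxohexyl chain and, at quaternary C10, an (E)-enal.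

Key step: step 8

Remark 1 (labels): ring A = C1 (acetoxy), C2, C3 (lactone C=O), ring O, C4 (gem-dimethyl), C5, C10 (methyl); ring B = C5–C10; ring C = C8 (methyl), C9, C11, C12=C13 (methyl), C14; ring D = spiro γ-lactone C14, C15, C16, C17(=O), O; ring E = furanone spiro at C16; α is the face of H-5 and H-9, β the face of the C8 and C10 methyls.
Remark 2: the methoxy-bearing C9 (compounds 7–12), C8 (12, 13) and C16 (23, 25) are carried as epimer mixtures, because these centres are erased or set later (steps 7, 8 and 17).
Remark 3: the (+)-(2R,8aS) oxaziridine is assumed to be the matched reagent for the required C16 configuration; if the sense proves opposite, its enantiomer is used.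

Step 1
Reactants: 1 4,4-dimethylcyclohexa-2,5-dien-1-one; 2 potassium vinyltrifluoroborate
Product: 3 (S)-4,4-dimethyl-5-vinylcyclohex-2-en-1-one
Conditions: [Rh(cod)2]PF6 (3 mol%), (S)-BINAP, toluene/H2O, 100 °C, 1 in excess
Reagents that add atoms: none
Why: Rhodium-catalysed asymmetric conjugate addition of the vinylborate to one of the two enantiotopic enone arms sets C5 (H-5 α) by catalyst control, and the excess of 1 suppresses addition to the second arm.

Step 2
Reactants: 3 (S)-4,4-dimethyl-5-vinylcyclohex-2-en-1-one
Product: 4 trans-4,4,6-trimethyl-5-vinylcyclohex-2-en-1-one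
Conditions: LiN(iPr)2, THF, −78 °C; MeI, −78 to 0 °C
Reagents that add atoms: iodomethane, CI
Why: Only C10 can be deprotonated (C4 is quaternary, the other α-carbon is vinylic) and the lithium dienolate is methylated anti to the neighbouring vinyl group (enolate alkylation); this configuration is transient because C10 is re-enolised in step 3.

Step 3
Reactants: 4 trans-4,4,6-trimethyl-5-vinylcyclohex-2-en-1-one; 5 1,1,3,3-tetramethoxypropane
Product: 7 6-(1,3,3-trimethoxypropyl)-4,4,6-trimethyl-5-vinylcyclohex-2-en-1-one, via silyl dienol ether 6 (not isolated)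
Conditions: LiN(iPr)2, THF, −78 °C, then Me3SiCl; solvent switch to CH2Cl2; 5 (excess), Me3SiOTf (cat.), −78 °C
Reagents that add atoms: chlorotrimethylsilane, C[Si](C)(C)Cl (silyl group of 6 only)
Why: The tetrasubstituted silyl dienol ether adds to the oxocarbenium ion from 5 (Mukaiyama-type acetal alkylation) anti to the C5 vinyl group, which makes C10 quaternary with the C9–C11–C12 arm α and the methyl β, cis to the vinyl group.

Step 4
Reactants: 7 6-(1,3,3-trimethoxypropyl)-4,4,6-trimethyl-5-vinylcyclohex-2-en-1-one
Product: 8 2α,3α-epoxy ketone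
Conditions: 30% H2O2, NaOH, MeOH, 0 °C
Reagents that add atoms: hydrogen peroxide, OO
Why: Weitz–Scheffer nucleophilic epoxidation touches only the enone, and hydroperoxide attacks C3 from the α face, anti to the axial β-methyl groups on C4 and C10, while the isolated vinyl group is inert.

Step 5
Reactants: 8 2α,3α-epoxy ketone
Product: 9 ring-A allylic alcohol (3α-OH, C1=C2)
Conditions: N2H4·H2O, AcOH (cat.), MeOH, 0 °C to rt
Reagents that add atoms: none
Why: Wharton transposition: the epoxy hydrazone fragments with loss of N2, moving the oxygen function from C1 to C3 with retention of the C3–O bond (3α-OH) and creating the C1=C2 alkene.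

Step 6
Reactants: 9 ring-A allylic alcohol (3α-OH, C1=C2); 10 2-bromopentan-3-one
Product: 12 ring-A allylic alcohol with 3-methyl-4-oxohexyl chain, via B-alkyl-9-BBN adduct 11 (not isolated)
Conditions: 9-BBN (excess), THF, rt to 50 °C; then 10, potassium 2,6-di-tert-butylphenoxide, THF, 0 °C; aqueous work-up
Reagents that add atoms: 9-borabicyclo[3.3.1]nonane, B1C2CCCC1CCC2 (boron unit of 11 only)
Why: 9-BBN hydroborates the terminal vinyl group anti-Markovnikov (the hindered ring alkene is left) and the primary alkyl group then migrates from boron to the α-carbon of the bromo ketone enolate (organoborane α-alkylation of an α-halo ketone), forming C7–C8 with C8 as an inconsequential epimer mixture.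

Step 7
Reactants: 12 ring-A allylic alcohol with 3-methyl-4-oxohexyl chain
Product: 13 keto enal
Conditions: TsOH·H2O (cat.), acetone/H2O, 40 °C
Reagents that add atoms: water, O
Why: Hydrolysis of the dimethyl acetal and acid-catalysed β-elimination of methanol from the resulting β-methoxy aldehyde unmask the conjugated enal as the favoured (E)-isomer, which also erases the C9 stereocentre.

Step 8
Reactants: 13 keto enal
Product: 15 tricyclic hydroxy enone, via Michael adduct 14 (not isolated)
Conditions: KOtBu (2.2 equiv), tBuOH/THF, 0 °C to rt, high dilution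
Reagents that add atoms: none
Why: tert-Butoxide enolises the ethyl ketone reversibly on both sides, but only the more substituted C8 enolate can reach the enal β-carbon C9 through a six-membered transition state, so a 6-(enolexo)-exo-trig Michael addition forms the C8–C9 bond and closes ring B; after proton transfer the C13 enolate of the same ketone attacks the C12 aldehyde (6-(enolendo)-exo-trig aldol) and E1cB loss of water closes ring C as the conjugated C12=C13 enone, which makes the cascade irreversible. The closest known reaction type is the Robinson-type annulation (Michael addition followed by aldol condensation) of a ketone with an enal, here run intramolecularly. C9 is set in a chair-like transition state for ring B, anchored by the trans-diequatorial C5 and C10 arms of ring A, in which the enal chain is equatorial and H-9 therefore axial and α. C8 is set in the same transition state: the large potassium enolate unit (C14) takes the equatorial site anti to C10 and the small methyl group the axial β site, which gives the trans B/C fusion. The step needs C8-over-C13 regioselectivity and trans-over-cis diastereoselectivity; the first is secured by ring size (attack from C13 would need an eight-membered ring) and reversible enolisation, the second by the equatorial preference of the two large groups on the forming ring. Side equilibria (oxa-Michael addition of the C3 alkoxide, aldol adducts that cannot dehydrate) are reversible and drain into the enone.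

Step 9
Reactants: 15 tricyclic hydroxy enone
Product: 16 1α,2α-epoxy-3α-alcohol
Conditions: VO(acac)2 (cat.), tBuOOH, CH2Cl2, 0 °C to rt
Reagents that add atoms: tert-butyl hydroperoxide, CC(C)(C)OO
Why: Hydroxyl-directed vanadium-catalysed epoxidation delivers oxygen to C1=C2 syn to the 3α-hydroxyl (also the face anti to the C10 methyl), setting the C1–O bond α, and leaves the electron-poor ring-C enone untouched.

Step 10
Reactants: 16 1α,2α-epoxy-3α-alcohol
Product: 17 1α,2α-epoxy-3-ketone
Conditions: 1,1,1-triacetoxy-1,1-dihydro-1,2-benziodoxol-3(1H)-one, NaHCO3, CH2Cl2, 0 °C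
Reagents that add atoms: none
Why: Mild periodinane oxidation of the secondary alcohol gives the α,β-epoxy ketone without opening the epoxide or touching C1.

Step 11
Reactants: 17 1α,2α-epoxy-3-ketone
Product: 18 1α-hydroxy-3-ketone
Conditions: PhSeSePh, NaBH4, EtOH, then AcOH, 0 °C
Reagents that add atoms: none
Why: Phenylselenide opens the epoxide at C2 (α to the ketone) and a second selenide removes the selenium to give the enolate, a known reductive cleavage of the Cα–O bond of α,β-epoxy ketones that retains the C1–O bond (1α-OH) and only adds reversibly to the hindered ring-C enone.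

Step 12
Reactants: 18 1α-hydroxy-3-ketone
Product: 19 1α-acetoxy-3-ketone
Conditions: Ac2O, pyridine, DMAP (cat.), CH2Cl2, 0 °C
Reagents that add atoms: acetic anhydride, CC(=O)OC(C)=O
Why: Nucleophile-catalysed acetylation esterifies the hindered axial alcohol, and the low temperature and weak base avoid β-elimination of the β-acetoxy ketone.

Step 13
Reactants: 19 1α-acetoxy-3-ketone
Product: 20 ring-A ε-lactone enone
Conditions: mCPBA, NaHCO3, CH2Cl2, rt
Reagents that add atoms: 3-chloroperoxybenzoic acid, OOC(=O)c1cccc(Cl)c1
Why: Baeyer–Villiger oxidation of the saturated C3 ketone with migration of the more substituted C4 gives the seven-membered lactone, while the conjugated, doubly hindered C14 enone reacts far more slowly with the peracid.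

Step 14
Reactants: 20 ring-A ε-lactone enone
Product: 21 exocyclic diene
Conditions: Zn, CH2Br2, TiCl4, THF/CH2Cl2, 0 °C to rt
Reagents that add atoms: dibromomethane, BrCBr
Why: The non-basic zinc/titanium methylene reagent (Takai–Lombardo-type methylenation) converts the hindered C14 ketone into the exocyclic methylene without attacking the lactone or acetate, giving the C15=C14–C13=C12 diene.

Step 15
Reactants: 21 exocyclic diene; 22 malonic acid
Product: 23 spiro γ-lactone acid
Conditions: Mn(OAc)3·2H2O (2.2 equiv), 22 (excess), AcOH, rt to 40 °C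
Reagents that add atoms: none
Why: Trivalent manganese generates the electrophilic malonyl radical, which adds to the terminal C15; the allylic radical is oxidised to the allyl cation and closed by a carboxyl group at C14 (5-exo) from the α face, anti to the axial C8 methyl, setting the spiro centre C14 (manganese-mediated oxidative lactone annulation).

Step 16
Reactants: 23 spiro γ-lactone acid; 24 tigloyl chloride
Product: 25 α-tigloyl spiro lactone
Conditions: MgCl2, Et3N, MeCN, 0 °C; then 24, 0 °C to rt
Reagents that add atoms: none
Why: The magnesium enolate of the malonic half-ester is C-acylated by the acid chloride and the acyl malonic acid loses CO2 (decarboxylative Claisen-type acylation), under conditions too mild to enolise the ring-A lactone.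

Step 17
Reactants: 25 α-tigloyl spiro lactone
Product: 26 16-hydroxy-16-tigloyl spiro lactone
Conditions: KN(SiMe3)2 (1.0 equiv), THF, −78 °C; (+)-(2R,8aS)-(camphorylsulfonyl)oxaziridine, −78 to −40 °C; AcOH quench
Reagents that add atoms: (+)-(2R,8aS)-(camphorylsulfonyl)oxaziridine, CC1(C)[C@@H]2CC[C@]13CS(=O)(=O)N4O[C@@]34C2
Why: Only the β-keto lactone is acidic enough for one equivalent of base, and the enantiopure N-sulfonyloxaziridine transfers oxygen to one face of the chelated enolate under reagent control (the substrate faces are sterically alike), setting quaternary C16.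

Step 18
Reactants: 26 16-hydroxy-16-tigloyl spiro lactone
Product: 27 CNP0131208.2
Conditions: Pd(OCOCF3)2 (10 mol%), O2 (1 atm), DMSO, 50 °C
Reagents that add atoms: none
Why: Divalent palladium activates the enone alkene for 5-endo attack by the tertiary hydroxyl (Wacker-type oxidative cyclisation of an α-hydroxy enone) and β-hydride elimination gives the 4,5-dimethylfuran-3(2H)-one without touching C16.

Compound list
1 | 4,4-dimethylcyclohexa-2,5-dien-1-one | CC1(C)C=CC(=O)C=C1 | starting material
2 | potassium vinyltrifluoroborate | [K+].C=C[B-](F)(F)F | starting material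
3 | (S)-4,4-dimethyl-5-vinylcyclohex-2-en-1-one (H-5 α, vinyl β) | O=C1C=CC(C)(C)[C@H](C=C)C1 | intermediate
4 | trans-4,4,6-trimethyl-5-vinylcyclohex-2-en-1-one (C5 as in 3, 6-methyl trans to vinyl) | O=C1C=CC(C)(C)[C@H](C=C)[C@H]1C | intermediate
5 | 1,1,3,3-tetramethoxypropane | COC(CC(OC)OC)OC | starting material
6 | 2-(trimethylsilyloxy)-1,5,5-trimethyl-6-vinylcyclohexa-1,3-diene (C6 as C5 of 3) | C[Si](C)(C)OC1=C(C)[C@@H](C=C)C(C)(C)C=C1 | intermediate
7 | 6-(1,3,3-trimethoxypropyl)-4,4,6-trimethyl-5-vinylcyclohex-2-en-1-one (C10 methyl β and cis to vinyl, three-carbon arm α; mixture at the methoxy carbon C9) | O=C1C=CC(C)(C)[C@H](C=C)[C@@]1(C)C(OC)CC(OC)OC | intermediate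
8 | 2α,3α-epoxide of 7 (epoxide trans to the vinyl group) | O=C1[C@H]2O[C@H]2C(C)(C)[C@H](C=C)[C@@]1(C)C(OC)CC(OC)OC | intermediate
9 | 4,6,6-trimethyl-4-(1,3,3-trimethoxypropyl)-5-vinylcyclohex-2-en-1-ol (3α-OH cis to the three-carbon arm, trans to vinyl) | C1=C[C@@H](O)C(C)(C)[C@H](C=C)[C@@]1(C)C(OC)CC(OC)OC | intermediate
10 | 2-bromopentan-3-one (racemic) | CCC(=O)C(C)Br | starting material
11 | B-alkyl-9-BBN adduct of 9 (boron on the terminal carbon C7) | C1=C[C@@H](O)C(C)(C)[C@H](CCB3C4CCCC3CCC4)[C@@]1(C)C(OC)CC(OC)OC | intermediate
12 | 6-[5-hydroxy-2,6,6-trimethyl-2-(1,3,3-trimethoxypropyl)cyclohex-3-en-1-yl]-4-methylhexan-3-one (ring stereocentres as in 9; mixture at C8 and C9) | C1=C[C@@H](O)C(C)(C)[C@H](CCC(C)C(=O)CC)[C@@]1(C)C(OC)CC(OC)OC | intermediate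
13 | (E)-3-[4-hydroxy-1,5,5-trimethyl-6-(3-methyl-4-oxohexyl)cyclohex-2-en-1-yl]prop-2-enal (ring stereocentres as in 9; mixture at C8) | C1=C[C@@H](O)C(C)(C)[C@H](CCC(C)C(=O)CC)[C@@]1(C)/C=C/C=O | intermediate
14 | bicyclic keto aldehyde (rings A and B; 3α-OH, C1=C2; C8 with β-methyl and α-propanoyl; C9 with 2-oxoethyl, H-9 α; H-5 α; C10 methyl β) | C1=C[C@@H](O)C(C)(C)[C@@H]2CC[C@@](C)(C(=O)CC)[C@H](CC=O)[C@@]12C | intermediate
15 | tricyclic hydroxy enone (rings A, B, C; 3α-OH, C1=C2, C12=C13, C14 ketone; methyls on C4 (two), C8 β, C10 β, C13; H-5 α, H-9 α) | C1=C[C@@H](O)C(C)(C)[C@@H]2CC[C@]3(C)[C@H](CC=C(C)C3=O)[C@@]12C | intermediate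
16 | 1α,2α-epoxy-3α-alcohol of the tricyclic enone | O1[C@H]2[C@@H]1[C@@H](O)C(C)(C)[C@@H]3CC[C@]4(C)[C@H](CC=C(C)C4=O)[C@@]23C | intermediate
17 | 1α,2α-epoxy-3-ketone of the tricyclic enone | O1[C@H]2[C@@H]1C(=O)C(C)(C)[C@@H]3CC[C@]4(C)[C@H](CC=C(C)C4=O)[C@@]23C | intermediate
18 | 1α-hydroxy-3,14-diketone (C12=C13 enone) | O[C@H]1CC(=O)C(C)(C)[C@@H]2CC[C@]3(C)[C@H](CC=C(C)C3=O)[C@@]12C | intermediate
19 | 1α-acetoxy-3,14-diketone (C12=C13 enone) | CC(=O)O[C@H]1CC(=O)C(C)(C)[C@@H]2CC[C@]3(C)[C@H](CC=C(C)C3=O)[C@@]12C | intermediate
20 | 1α-acetoxy ring-A ε-lactone (oxygen between C3 and C4) with ring-C enone | CC(=O)O[C@H]1CC(=O)OC(C)(C)[C@@H]2CC[C@]3(C)[C@H](CC=C(C)C3=O)[C@@]12C | intermediate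
21 | 1α-acetoxy ring-A ε-lactone with C14 exocyclic methylene (C15) conjugated to C12=C13 | CC(=O)O[C@H]1CC(=O)OC(C)(C)[C@@H]2CC[C@]3(C)[C@H](CC=C(C)C3=C)[C@@]12C | intermediate
22 | malonic acid | OC(=O)CC(=O)O | starting material
23 | spiro γ-lactone acid (ring D closed, lactone oxygen α on C14, C16 bearing CO2H as an epimer mixture) | CC(=O)O[C@H]1CC(=O)OC(C)(C)[C@@H]2CC[C@]3(C)[C@H](CC=C(C)[C@@]34CC(C(=O)O)C(=O)O4)[C@@]12C | intermediate
24 | tigloyl chloride, (E)-2-methylbut-2-enoyl chloride | C/C=C(\C)C(=O)Cl | starting material
25 | α-tigloyl spiro γ-lactone (C16 epimer mixture, enolisable) | CC(=O)O[C@H]1CC(=O)OC(C)(C)[C@@H]2CC[C@]3(C)[C@H](CC=C(C)[C@@]34CC(C(=O)/C(C)=C/C)C(=O)O4)[C@@]12C | intermediate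
26 | 16-hydroxy-16-tigloyl spiro γ-lactone (C16 as in the target) | CC(=O)O[C@H]1CC(=O)OC(C)(C)[C@@H]2CC[C@]3(C)[C@H](CC=C(C)[C@@]34C[C@@](O)(C(=O)/C(C)=C/C)C(=O)O4)[C@@]12C | intermediate
27 | CNP0131208.2 | CC(=O)O[C@H]1CC(=O)OC(C)(C)[C@@H]2CC[C@]3(C)[C@H](CC=C(C)[C@@]34C[C@]3(OC(C)=C(C)C3=O)C(=O)O4)[C@@]12C | target

Total steps: 18. Longest linear sequence: 18 steps (1 to 27); all other inputs are commercial.

The three steps most likely to fail

Step 8. Under equilibrating alkoxide conditions the Michael adduct may be drained through the other enolate face (acyl group axial), eroding the trans selectivity at C8, or oligomerisation may outrun the aldol closure. The fallback is a kinetically controlled, Lewis-acid route. It sets out from 13, which is converted with Me3SiOTf/Et3N into the bis-silylated silyl enol ether F1 (the hydroxyl is silylated as well). F1 is cyclised at −78 °C with TiCl4 in an irreversible intramolecular Mukaiyama–Michael addition, and acidic aqueous work-up removes both silyl groups to give keto aldehyde 14, now isolated. A separate acid-catalysed aldol condensation (TsOH, benzene, water removal) closes ring C, and the route is rejoined at 15.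

Step 15. The first-formed carboxy lactone may be oxidised again and add to a second diene, acetate may capture the allyl cation, or the carboxyl group may attack the β face. The fallback uses two-electron chemistry and sets out from 21. N-Iodosuccinimide and mono-allyl malonate should place iodine on C15 and the carboxylate on the tertiary allylic C14 from the α face, giving iodo ester F2. K2CO3 in DMF closes ring D by intramolecular C-alkylation of the malonate (5-exo-tet) to allyl ester F3, and Pd(PPh3)4 with morpholine removes the allyl group, so the route is rejoined at 23.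

Step 17. The oxaziridine may discriminate poorly between two sterically similar enolate faces, or the tertiary α-hydroxy β-keto lactone may undergo retro-Claisen cleavage on work-up. The fallback is a direct oxidative union that forms ring D and brings in ring E in one operation. Methyl glycolate and methyl 2-methyl-3-oxobutanoate are condensed under acid catalysis to enol ether diester F4, Dieckmann cyclisation (NaOMe) gives methyl 3-hydroxy-4,5-dimethylfuran-2-carboxylate F5, and saponification gives 3-hydroxy-4,5-dimethylfuran-2-carboxylic acid F6. The fallback then sets out from 21: Mn(OAc)3·2H2O and F6 in AcOH should add the furanone radical to C15 and close the lactone on C14 from the α face. This returns directly to 27, but C16 is then formed without control, so 27 would have to be separated from its C16 epimer by chromatography.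

Further compounds
F1 | step 8 | bis(trimethylsilyl) derivative of 13 (3α-silyl ether and tetrasubstituted C8=C14 silyl enol ether) | C1=C[C@@H](O[Si](C)(C)C)C(C)(C)[C@H](CCC(C)=C(CC)O[Si](C)(C)C)[C@@]1(C)/C=C/C=O
F2 | step 15 | C15 iodide with the C14 α-oxygen esterified by mono-allyl malonate | CC(=O)O[C@H]1CC(=O)OC(C)(C)[C@@H]2CC[C@]3(C)[C@H](CC=C(C)[C@]3(CI)OC(=O)CC(=O)OCC=C)[C@@]12C
F3 | step 15 | allyl ester of 23 | CC(=O)O[C@H]1CC(=O)OC(C)(C)[C@@H]2CC[C@]3(C)[C@H](CC=C(C)[C@@]34CC(C(=O)OCC=C)C(=O)O4)[C@@]12C
F4 | step 17 | methyl 3-(2-methoxy-2-oxoethoxy)-2-methylbut-2-enoate | COC(=O)COC(C)=C(C)C(=O)OC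
F5 | step 17 | methyl 3-hydroxy-4,5-dimethylfuran-2-carboxylate | COC(=O)c1oc(C)c(C)c1O
F6 | step 17 | 3-hydroxy-4,5-dimethylfuran-2-carboxylic acid | Cc1oc(C(=O)O)c(O)c1C
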